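## Analysis of the target

The target is a cembrane-type 14-membered carbocycle. The ring carbons are numbered C1 to C14 so that C1 carries the isopropyl group (C15–C17), C4 the methyl C18, C8 the hydroxymethyl C19 and C12 the methyl C20. The C14 ketone is conjugated with the C1=C2 alkene (E: C14 and C3 trans, a trans ring alkene), and C2 is bonded to the trisubstituted C3–C4 epoxide (3S,4R; C2 and C5 cis on the oxirane). The C9 ketone is flanked by the C8 hydroxymethyl centre (8S), and the C12 methyl (12R) is syn to the C13 hydroxyl (13S), which is α to the C14 ketone. The five stereocentres form three clusters (C3/C4, C8, C12/C13) insulated by the CH2 runs C5–C7 and C10–C11, so none can be relayed from another and each must be set absolutely. Sensitive groups are the γ,δ-epoxy enone (acid, SN2′ opening), the β-hydroxy ketone C19/C8/C9 (C8 epimerisation, retro-aldol, dehydration) and the α-ketol C13/C14 (epimerisation, ketol shift). The hard part is to close the 14-membered ring while delivering a trisubstituted E-enone with a branched α-substituent and a cis-epoxide on one face next to it. The feature exploited is the array C14(=O)–C1(iPr)=C2–C3(O)C4. Read backwards it is an oxidised 1,3-dien-14-ol, the product of joining an aldehyde carbon (C14) to the remote alkyne carbon (C1) of a C1≡C2–C3=C4 enyne with syn delivery of hydrogen to C2. A second feature is that C9–C14 with C20 is the backbone of (R)-citronellal, with C12 already correct.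

## Retrosynthetic reasoning

**30 ⇐ 29 ⇐ 28.** The two hydroxyls are unmasked last from silyl ethers (29), because the free aldol and ketol units tolerate little. The epoxide is taken back to the (3Z)-alkene of dienone 28. Only the Z-alkene gives the cis-epoxide. C3=C4 is the electron-rich alkene of 28, while C1=C2 is deactivated by the C14 carbonyl. A chiral dioxirane can therefore place the oxygen regioselectively and with reagent control of the face.

**28 ⇐ 27 ⇐ 26 (key disconnection, C14–C1).** The C14 ketone is taken back to the carbinol 27, and the ring is opened between C14 and C1 to give the acyclic enyne aldehyde 26. Cutting here removes the ring and the trisubstituted enone geometry in one operation and leaves only sp and sp2 carbons at the western end. The forward reaction, a nickel-catalysed reductive alkyne–aldehyde coupling, must bond C14 to C1 and not to C2, add hydrogen syn at C2 (which gives 1E), and close the ring rather than oligomerise. The C3=C4 alkene serves twice, first as the element that directs nickel to C1 and then as the epoxide precursor. The C14 stereocentre formed is irrelevant.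

**26 ⇐ 24 ⇐ 23 ⇐ 22 ⇐ 13 + 20 (C8–C9).** The β-hydroxy ketone is opened by an aldol disconnection in which C19 is the carbonyl of the acyl oxazolidinone 13 and C9 the aldehyde carbon of 20. The auxiliary sets C8 during the fragment union. C19 is then reduced to the hydroxymethyl group and the C9 carbinol oxidised to the ketone. This avoids a late hydroxymethylation of a macrocyclic ketone, which would face a C8/C10 regiochemistry problem.

**20 ⇐ 18 ⇐ 17 ⇐ 16 ⇐ 14.** Aldehyde 20 is the C1–C6 portion of (R)-citronellal 14: its aldehyde carbon becomes C14, its methyl-bearing carbon is C12 (R), and ozonolysis of its trisubstituted alkene reveals C9. The only stereocentre to add is C13, by a catalyst-controlled α-aminoxylation of 14.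

**13 ⇐ 10 ⇐ 9 ⇐ 8 ⇐ 3 + 4 + 2 (C4–C5 and C2–C3).** The Z-trisubstituted enyne comes from a one-pot three-component assembly. The alkylcopper from bromide 3 adds syn across propyne 4 (alkenylcopper 7), and 7 is coupled with bromoalkyne 2, made from 3-methylbut-1-yne 1. The syn addition fixes C2 cis to C5, and the isopropyl group arrives with the alkyne. Acid 10 is then loaded onto oxazolidinone 11.

## Alternatives that were turned down

**Alternative 1:** (textbook) Disconnection of C1=C2; forward key step an intramolecular Horner–Wadsworth–Emmons olefination of the seco phosphonate–aldehyde A1, with the epoxide installed earlier by asymmetric epoxidation of an allylic alcohol. Turned down because the nucleophile is a fully substituted, isopropyl-branched phosphonate carbanion next to the C13 siloxy group, so addition is slow and the two diastereomeric addition pathways are similarly congested (weak E/Z bias). The base it needs also acts on the α,β-epoxy aldehyde, on the C9 ketone with its β-siloxy group (E1cB) and on C13. The epoxy aldehyde end costs its own stereoselective sequence, so no steps are saved.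

**Alternative 2:** Disconnection at C10=C11, an alkene that must then be saturated; forward key step a ring-closing metathesis with a second-generation Grubbs catalyst to macrocycle A2, followed by conjugate reduction. Turned down because the ring closure builds none of the target's functionality or stereocentres. The reduction would have to distinguish the C9 enone from the C14 enone and spare a vinyl epoxide that hydride and copper hydride reagents open in the SN2′ sense. Moving the reduction earlier forces the epoxy enone to be built on the macrocycle without stereocontrol.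

**Alternative 3:** Disconnection at C1≡C2; forward key step a ring-closing alkyne metathesis to cycloalkyne A3, then hydroxyl-directed trans-hydrostannation (tin on C1, hydrogen on C2, E by mechanism) and replacement of tin by isopropyl. Turned down because the last operation, cross-coupling of a secondary alkyl group onto a hindered alkenylstannane flanked by the C14 carbinol, has no reliable basis and invites isopropyl to n-propyl isomerisation on palladium. The propargylic epoxide of A3 is exposed to SN2′ opening under the hydrostannation. Two capped alkynes and three post-cyclisation operations also make the route longer than one in which the isopropyl group arrives with the alkyne.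

Key step: step 14

Remark: C14 of 27 is formed as both epimers; this is accepted because step 15 converts C14 into the ketone.
Remark: metal and boron alkoxides that are only hydrolysed on work-up, and species that exist only inside a catalytic cycle, are described in the Why lines and carry no number.

## Steps

Step 1
Reactants: 1 3-methylbut-1-yne
Product: 2 1-bromo-3-methylbut-1-yne
Conditions: NBS, AgNO3 (cat.), acetone, rt
Reagents that add atoms: N-bromosuccinimide, O=C1CCC(=O)N1Br
Why: Silver-acetylide-mediated electrophilic bromination of a terminal alkyne; it gives the alkynyl electrophile that carries C1, C2 and the isopropyl group.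

Step 2
Reactants: 3 (5-bromopentyloxy)(tert-butyl)dimethylsilane; 4 propyne; 2 1-bromo-3-methylbut-1-yne
Product: 8 tert-butyl{[(6Z)-6,10-dimethylundec-6-en-8-yn-1-yl]oxy}dimethylsilane, via Grignard reagent 5 (not isolated), via alkylcopper 6 (not isolated), via alkenylcopper 7 (not isolated)
Conditions: Mg, Et2O; CuBr·SMe2, Et2O/Me2S, −45 °C; 4, −25 °C; then 2, TMEDA, THF, −20 °C to rt
Reagents that add atoms: magnesium, [Mg] (held in 5 only); CuBr·SMe2, Br[Cu].CSC (copper held in 6 and 7 only)
Why: Carbocupration of a terminal alkyne: the alkylcopper adds syn across propyne with the alkyl group on the internal carbon (C4) and copper on the terminal one (C3). The alkenylcopper then couples with the 1-bromoalkyne with retention, so C2 ends cis to C5 (3Z in target numbering) by mechanism.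

Step 3
Reactants: 8 enyne silyl ether
Product: 9 (6Z)-6,10-dimethylundec-6-en-8-yn-1-ol
Conditions: Bu4NF, THF, 0 °C to rt
Reagents that add atoms: none
Why: Fluoride cleavage of the primary silyl ether; the enyne is inert.

Step 4
Reactants: 9 enyne alcohol
Product: 10 (6Z)-6,10-dimethylundec-6-en-8-ynoic acid
Conditions: TEMPO (2,2,6,6-tetramethylpiperidin-1-oxyl, cat.), PhI(OAc)2, MeCN/H2O, rt
Reagents that add atoms: water, O
Why: Oxoammonium oxidation of the primary alcohol to the aldehyde and, through its hydrate, to the acid; the near-neutral medium leaves the Z-enyne untouched.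

Step 5
Reactants: 10 enyne acid; 11 (4R)-4-benzyl-1,3-oxazolidin-2-one
Product: 13 (4R)-4-benzyl-3-[(6Z)-6,10-dimethylundec-6-en-8-ynoyl]-1,3-oxazolidin-2-one, via mixed pivalic anhydride 12 (not isolated)
Conditions: PivCl, Et3N, THF, −20 °C; then 11, LiCl, −20 °C to rt
Reagents that add atoms: pivaloyl chloride, CC(C)(C)C(=O)Cl (held in 12 only)
Why: N-Acylation of the LiCl-activated oxazolidinone by the mixed anhydride at its less hindered carbonyl; it installs the auxiliary that will set C8.

Step 6
Reactants: 14 (R)-citronellal [(3R)-3,7-dimethyloct-6-enal]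
Product: 16 (2S,3R)-3,7-dimethyl-2-[(phenylamino)oxy]oct-6-en-1-ol, via aminoxy aldehyde 15 (not isolated)
Conditions: PhNO, D-proline (cat.), DMSO, rt; then NaBH4, EtOH, 0 °C
Reagents that add atoms: nitrosobenzene, O=Nc1ccccc1
Why: Proline-catalysed α-aminoxylation (enamine catalysis): the D-proline enamine attacks the nitroso oxygen on the face directed by the carboxylic acid and sets C13 as S under catalyst control, independent of the C12 methyl. Immediate reduction prevents epimerisation of the α-oxy aldehyde.

Step 7
Reactants: 16 aminoxy alcohol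
Product: 17 (2S,3R)-3,7-dimethyloct-6-ene-1,2-diol
Conditions: Zn, AcOH/EtOH, rt
Reagents that add atoms: none
Why: Reductive N–O cleavage by zinc in acetic acid; the trisubstituted alkene and both stereocentres are untouched.

Step 8
Reactants: 17 diol
Product: 18 (2S,3R)-3,7-dimethyl-1,2-bis(triethylsilyloxy)oct-6-ene
Conditions: Et3SiCl, imidazole, DMF, 0 °C to rt
Reagents that add atoms: chlorotriethylsilane, CC[Si](Cl)(CC)CC
Why: Silylation of both hydroxyls; the primary triethylsilyl ether is the latent C14 aldehyde and the secondary one protects O13 to the end.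

Step 9
Reactants: 18 bis(silyl ether)
Product: 20 (4R,5S)-4-methyl-5,6-bis(triethylsilyloxy)hexanal, via ozonide 19 (not isolated)
Conditions: O3, CH2Cl2, −78 °C; PPh3, −78 °C to rt
Reagents that add atoms: ozone, [O-][O+]=O
Why: Ozonolysis of the only alkene with reductive work-up releases the C9 aldehyde and removes the three surplus carbons as acetone.

Step 10
Reactants: 13 acyl oxazolidinone; 20 aldehyde
Product: 22 (4R)-4-benzyl-3-[(2R,3S,6R,7S)-2-[(4Z)-4,8-dimethylnon-4-en-6-yn-1-yl]-3-hydroxy-6-methyl-7,8-bis(triethylsilyloxy)octanoyl]-1,3-oxazolidin-2-one, via boron enolate 21 (not isolated)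
Conditions: Bu2BOTf, iPr2NEt, CH2Cl2, −78 to 0 °C; 20, −78 to 0 °C; pH 7 buffer, MeOH, H2O2, 0 °C
Reagents that add atoms: dibutylboron triflate, CCCCB(CCCC)OS(=O)(=O)C(F)(F)F (held in 21 only)
Why: Evans syn-aldol through the Z-boron enolate and a Zimmerman–Traxler chair; the (R)-benzyl group blocks one enolate face, so C8 is formed with the configuration that is 8S in the target. The syn C9 carbinol is oxidised later, and the step joins the two fragments.

Step 11
Reactants: 22 syn-aldol imide
Product: 23 (2S,3S,6R,7S)-2-[(4Z)-4,8-dimethylnon-4-en-6-yn-1-yl]-6-methyl-7,8-bis(triethylsilyloxy)octane-1,3-diol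
Conditions: LiBH4, MeOH (1 equiv), THF, 0 °C
Reagents that add atoms: none
Why: Reductive removal of the auxiliary by LiBH4 turns the imide carbonyl into the C19 hydroxymethyl group without touching C8; the oxazolidinone 11 is recovered.

Step 12
Reactants: 23 1,3-diol
Product: 24 (2S,3S,6R,7S)-1-(tert-butyldimethylsilyloxy)-2-[(4Z)-4,8-dimethylnon-4-en-6-yn-1-yl]-6-methyl-7,8-bis(triethylsilyloxy)octan-3-ol
Conditions: t-BuMe2SiCl, imidazole, CH2Cl2, −20 to 0 °C
Reagents that add atoms: tert-butylchlorodimethylsilane, CC(C)(C)[Si](C)(C)Cl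
Why: Selective silylation of the primary C19 hydroxyl over the hindered secondary C9 hydroxyl.

Step 13
Reactants: 24 C19 silyl ether with free C9 hydroxyl
Product: 26 (2S,3R,7S,11Z)-7-[(tert-butyldimethylsilyloxy)methyl]-3,11,15-trimethyl-6-oxo-2-(triethylsilyloxy)hexadec-11-en-13-ynal, via bis(alkoxysulfonium) salt 25 (not isolated)
Conditions: (COCl)2, DMSO, CH2Cl2, −78 °C, then −35 °C; Et3N, −78 to 0 °C
Reagents that add atoms: dimethyl sulfoxide, CS(C)=O; oxalyl chloride, O=C(Cl)C(=O)Cl (atoms of both held in 25 only)
Why: Swern oxidation: the activated sulfoxide takes up the free C9 carbinol at −78 °C and, on warming, converts the unhindered primary triethylsilyl ether into its alkoxysulfonium ion (chloride removes silicon), so base gives the C9 ketone and the C14 aldehyde together. The secondary triethylsilyl and primary tert-butyldimethylsilyl ethers are too hindered to react.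

Step 14
Reactants: 26 enyne keto aldehyde
Product: 27 (1E,3Z,8S,12R,13S)-19-(tert-butyldimethylsilyloxy)-14-hydroxy-13-(triethylsilyloxy)cembra-1,3-dien-9-one (both C14 epimers)
Conditions: Ni(cod)2 (20 mol %), PBu3 (40 mol %), Et3B (3 equiv), toluene, rt; 26 added by syringe pump to high dilution
Reagents that add atoms: none
Why: Zerovalent nickel binds the alkyne and the aldehyde and undergoes oxidative cyclisation to an oxanickelacyclopentene, which forms the C14–C1 bond. Ethyl transfer from Et3B (boron ends on O14), β-hydride elimination of ethene and C–H reductive elimination then place hydrogen on C2 cis to C14, so the 1E geometry follows from the mechanism. The closest known reaction type is the nickel-catalysed reductive coupling of alkynes with aldehydes, which includes ynal macrocyclisations to rings of this size and alkene-directed couplings of 1,3-enynes. The 14-membered ring closes in the endo mode, with both alkyne carbons becoming ring members. The new C14 stereocentre is not controlled (a Felkin bias from C13 is expected) and need not be, since both epimers converge in step 15. Regioselectivity for C1 over C2 is secured by the conjugated C3=C4 alkene, which coordinates nickel and steers C–C bond formation to the alkyne carbon remote from it; attack at C2 would also require a 13-membered ring with an exocyclic alkene. The aldehyde reacts in preference to the C9 ketone, which is far less prone to oxidative cyclisation and could only close a nine-membered ring. Slow addition keeps ring closure ahead of intermolecular coupling, and the 3Z alkene and the centres C8, C12 and C13 are not touched.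

Step 15
Reactants: 27 macrocyclic dienol
Product: 28 (1E,3Z,8S,12R,13S)-19-(tert-butyldimethylsilyloxy)-13-(triethylsilyloxy)cembra-1,3-diene-9,14-dione
Conditions: Dess–Martin periodinane, NaHCO3, CH2Cl2, 0 °C to rt
Reagents that add atoms: none
Why: Buffered hypervalent-iodine oxidation of the allylic carbinol; both C14 epimers give the same dienone, and the non-basic medium spares C13 and C8.

Step 16
Reactants: 28 macrocyclic dienone
Product: 29 (1E,3S,4R,8S,12R,13S)-19-(tert-butyldimethylsilyloxy)-3,4-epoxy-13-(triethylsilyloxy)cembr-1-ene-9,14-dione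
Conditions: L-fructose-derived Shi ketone (1,2:4,5-di-O-isopropylidene-β-L-erythro-2,3-hexodiulo-2,6-pyranose, 0.5 equiv), KHSO5 (Oxone), K2CO3, Bu4NHSO4 (cat.), MeCN/CH2(OMe)2, aq. Na2B4O7 buffer, 0 °C
Reagents that add atoms: potassium peroxymonosulfate (KHSO5), [K+].[O-]S(=O)(=O)OO
Why: Shi epoxidation: the chiral dioxirane transfers oxygen to the electron-richer distal C3=C4 alkene, while C1=C2 is deactivated by the carbonyl and screened by the isopropyl group. The transfer is concerted, so the Z-alkene gives the cis-epoxide. The spiro transition-state model for a trisubstituted alkene predicts that the L-series ketone delivers oxygen to the face that gives 3S,4R.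

Step 17
Reactants: 29 bis-silylated epoxy enone
Product: 30 (1E,3S,4R,8S,12R,13S)-3,4-epoxy-13,19-dihydroxycembr-1-ene-9,14-dione (target)
Conditions: HF·pyridine, pyridine, THF, 0 °C to rt
Reagents that add atoms: none
Why: Fluoride-mediated cleavage of both silyl ethers under pyridine-buffered, non-basic conditions chosen to leave the vinyl epoxide, the β-hydroxy ketone and the α-ketol intact.

## Compound list

1 | 3-methylbut-1-yne | CC(C)C#C | starting material
2 | 1-bromo-3-methylbut-1-yne | CC(C)C#CBr | intermediate
3 | (5-bromopentyloxy)(tert-butyl)dimethylsilane | BrCCCCCO[Si](C)(C)C(C)(C)C | starting material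
4 | propyne | CC#C | starting material
5 | [5-(tert-butyldimethylsilyloxy)pentyl]magnesium bromide | Br[Mg]CCCCCO[Si](C)(C)C(C)(C)C | intermediate
6 | [5-(tert-butyldimethylsilyloxy)pentyl]copper (MgBr2/Me2S complex) | [Cu]CCCCCO[Si](C)(C)C(C)(C)C | intermediate
7 | (Z)-[7-(tert-butyldimethylsilyloxy)-2-methylhept-1-en-1-yl]copper | [Cu]/C=C(/C)CCCCCO[Si](C)(C)C(C)(C)C | intermediate
8 | tert-butyl{[(6Z)-6,10-dimethylundec-6-en-8-yn-1-yl]oxy}dimethylsilane | CC(C)C#C/C=C(/C)CCCCCO[Si](C)(C)C(C)(C)C | intermediate
9 | (6Z)-6,10-dimethylundec-6-en-8-yn-1-ol | CC(C)C#C/C=C(/C)CCCCCO | intermediate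
10 | (6Z)-6,10-dimethylundec-6-en-8-ynoic acid | CC(C)C#C/C=C(/C)CCCCC(=O)O | intermediate
11 | (4R)-4-benzyl-1,3-oxazolidin-2-one | O=C1OC[C@@H](Cc2ccccc2)N1 | starting material
12 | (6Z)-6,10-dimethylundec-6-en-8-ynoic pivalic anhydride | CC(C)C#C/C=C(/C)CCCCC(=O)OC(=O)C(C)(C)C | intermediate
13 | (4R)-4-benzyl-3-[(6Z)-6,10-dimethylundec-6-en-8-ynoyl]-1,3-oxazolidin-2-one | CC(C)C#C/C=C(/C)CCCCC(=O)N1[C@H](Cc2ccccc2)COC1=O | intermediate
14 | (R)-citronellal, (3R)-3,7-dimethyloct-6-enal | CC(C)=CCC[C@@H](C)CC=O | starting material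
15 | (2S,3R)-3,7-dimethyl-2-[(phenylamino)oxy]oct-6-enal | CC(C)=CCC[C@@H](C)[C@H](ONc1ccccc1)C=O | intermediate
16 | (2S,3R)-3,7-dimethyl-2-[(phenylamino)oxy]oct-6-en-1-ol | CC(C)=CCC[C@@H](C)[C@H](ONc1ccccc1)CO | intermediate
17 | (2S,3R)-3,7-dimethyloct-6-ene-1,2-diol | CC(C)=CCC[C@@H](C)[C@H](O)CO | intermediate
18 | (2S,3R)-3,7-dimethyl-1,2-bis(triethylsilyloxy)oct-6-ene | CC(C)=CCC[C@@H](C)[C@H](O[Si](CC)(CC)CC)CO[Si](CC)(CC)CC | intermediate
19 | 3,3-dimethyl-5-[(3R,4S)-3-methyl-4,5-bis(triethylsilyloxy)pentyl]-1,2,4-trioxolane (ozonide of 18) | CC1(C)OOC(CC[C@@H](C)[C@H](O[Si](CC)(CC)CC)CO[Si](CC)(CC)CC)O1 | intermediate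
20 | (4R,5S)-4-methyl-5,6-bis(triethylsilyloxy)hexanal | O=CCC[C@@H](C)[C@H](O[Si](CC)(CC)CC)CO[Si](CC)(CC)CC | intermediate
21 | Z-dibutylboron enolate of 13 | CC(C)C#C/C=C(/C)CCC/C=C(\OB(CCCC)CCCC)N1[C@H](Cc2ccccc2)COC1=O | intermediate
22 | (4R)-4-benzyl-3-[(2R,3S,6R,7S)-2-[(4Z)-4,8-dimethylnon-4-en-6-yn-1-yl]-3-hydroxy-6-methyl-7,8-bis(triethylsilyloxy)octanoyl]-1,3-oxazolidin-2-one | CC(C)C#C/C=C(/C)CCC[C@@H](C(=O)N1[C@H](Cc2ccccc2)COC1=O)[C@@H](O)CC[C@@H](C)[C@H](O[Si](CC)(CC)CC)CO[Si](CC)(CC)CC | intermediate
23 | (2S,3S,6R,7S)-2-[(4Z)-4,8-dimethylnon-4-en-6-yn-1-yl]-6-methyl-7,8-bis(triethylsilyloxy)octane-1,3-diol | CC(C)C#C/C=C(/C)CCC[C@@H](CO)[C@@H](O)CC[C@@H](C)[C@H](O[Si](CC)(CC)CC)CO[Si](CC)(CC)CC | intermediate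
24 | (2S,3S,6R,7S)-1-(tert-butyldimethylsilyloxy)-2-[(4Z)-4,8-dimethylnon-4-en-6-yn-1-yl]-6-methyl-7,8-bis(triethylsilyloxy)octan-3-ol | CC(C)C#C/C=C(/C)CCC[C@@H](CO[Si](C)(C)C(C)(C)C)[C@@H](O)CC[C@@H](C)[C@H](O[Si](CC)(CC)CC)CO[Si](CC)(CC)CC | intermediate
25 | bis(dimethylalkoxysulfonium) dichloride of 24 (sulfonium on O9 and O14) | CC(C)C#C/C=C(/C)CCC[C@@H](CO[Si](C)(C)C(C)(C)C)[C@@H](O[S+](C)C)CC[C@@H](C)[C@H](O[Si](CC)(CC)CC)CO[S+](C)C.[Cl-].[Cl-] | intermediate
26 | (2S,3R,7S,11Z)-7-[(tert-butyldimethylsilyloxy)methyl]-3,11,15-trimethyl-6-oxo-2-(triethylsilyloxy)hexadec-11-en-13-ynal | CC(C)C#C/C=C(/C)CCC[C@@H](CO[Si](C)(C)C(C)(C)C)C(=O)CC[C@@H](C)[C@H](O[Si](CC)(CC)CC)C=O | intermediate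
27 | (1E,3Z,8S,12R,13S)-19-(tert-butyldimethylsilyloxy)-14-hydroxy-13-(triethylsilyloxy)cembra-1,3-dien-9-one, both C14 epimers | CC(C)/C1=C\C=C(C)/CCC[C@@H](CO[Si](C)(C)C(C)(C)C)C(=O)CC[C@@H](C)[C@H](O[Si](CC)(CC)CC)C1O | intermediate
28 | (1E,3Z,8S,12R,13S)-19-(tert-butyldimethylsilyloxy)-13-(triethylsilyloxy)cembra-1,3-diene-9,14-dione | CC(C)/C1=C\C=C(C)/CCC[C@@H](CO[Si](C)(C)C(C)(C)C)C(=O)CC[C@@H](C)[C@H](O[Si](CC)(CC)CC)C1=O | intermediate
29 | (1E,3S,4R,8S,12R,13S)-19-(tert-butyldimethylsilyloxy)-3,4-epoxy-13-(triethylsilyloxy)cembr-1-ene-9,14-dione | CC(C)/C1=C\[C@@H]2O[C@]2(C)CCC[C@@H](CO[Si](C)(C)C(C)(C)C)C(=O)CC[C@@H](C)[C@H](O[Si](CC)(CC)CC)C1=O | intermediate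
30 | (1E,3S,4R,8S,12R,13S)-3,4-epoxy-13,19-dihydroxycembr-1-ene-9,14-dione | CC(C)/C1=C\[C@@H]2O[C@]2(C)CCC[C@@H](CO)C(=O)CC[C@@H](C)[C@H](O)C1=O | target

## Step count and least certain steps

Total: 17 steps. Longest linear sequence: 13 steps (steps 1–5 and 10–17, from 1); the branch from 14 (steps 6–9 and 10–17) has 12.

**Step 14 (key step).** Two processes may defeat it. Intermolecular coupling may outrun ring closure, because a 14-membered ring carries an entropic cost. C–C bond formation may also drift to C2, because the isopropyl group makes C1 the more hindered alkyne terminus and the directing alkene is trisubstituted and Z.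

Fallback (sets out from 1 and from alkenylcopper 7 of step 2, returns at 27): the C14–C1 bond is made by a Nozaki–Hiyama–Kishi ring closure of an alkenyl iodide whose position and geometry are fixed by construction.
- Iodine adds anti to 1 (I2, CH2Cl2) to give (E)-1,2-diiodo-3-methylbut-1-ene F1.
- Alkenylcopper 7 is transmetallated with ZnBr2 to the alkenylzinc bromide F2. F2 is coupled with F1 under Pd(PPh3)4 (Negishi coupling) at the less hindered terminal C–I bond, with retention on both partners, to give the (6Z,8E)-9-iodo diene silyl ether F3.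
- F3 is taken through the operations of steps 3 to 5 (alcohol F4, acid F5, mixed pivalic anhydride F6, imide F7), of step 10 with 20 (boron enolate F8, aldol adduct F9), of step 11 (diol F10), of step 12 (C19 silyl ether F11) and of step 13 (bis(alkoxysulfonium) salt F12, iodo keto aldehyde F13).
- F13 is closed with CrCl2 and catalytic NiCl2 in DMSO/THF at high dilution. The alkenylchromium species adds only to the aldehyde, with retention of the C1=C2 geometry, and gives 27.

**Step 16.** The most likely failure is poor or reversed facial selectivity, because the ring conformation exposes one face of C3=C4 and may override the ketone catalyst. The basic medium may also cause β-elimination of the C19 siloxy group or epimerisation at C13.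

Fallback (sets out from 28, returns at 29): a halohydrin route whose first step is non-basic and which delivers oxygen to the face opposite to the one an electrophile reaches directly. NBS in aqueous THF at 0 °C adds bromine to C3 from the exposed face and water anti at the tertiary C4 to give the (3R,4R)-bromohydrin F14. Ag2O in THF then closes the oxirane by displacement at C3 with inversion, which gives the cis-epoxide 29. This is the useful outcome exactly when the ring, not the catalyst, decides the face.

**Step 13.** The oxidative desilylation may be unselective (attack on the secondary triethylsilyl ether at O13) or incomplete, the C9 alkoxysulfonium ion may decompose during the warm period, and triethylamine may epimerise the α-siloxy aldehyde.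

Fallback (sets out from 24, returns at 26): PPTS in MeOH/CH2Cl2 at 0 °C removes only the primary triethylsilyl group to give the diol F15. Dess–Martin periodinane with NaHCO3 then oxidises the C9 and C14 carbinols together to 26.

**Step 2.** The coupling of the alkenylcopper with the bromoalkyne may be diverted into halogen–copper exchange and homocoupling, and the carbocupration may be incomplete with the siloxy-substituted alkylcopper.

Fallback (sets out from alkenylcopper 7 and from 1, returns at 8): 7 is quenched with iodine to give the alkenyl iodide F16 with retention. F16 is joined to 1 by a Sonogashira coupling (PdCl2(PPh3)2, CuI, Et3N), again with retention, which makes step 1 unnecessary.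

## Further compounds

F1 | step 14 | (E)-1,2-diiodo-3-methylbut-1-ene | CC(C)/C(I)=C\I
F2 | step 14 | (Z)-[7-(tert-butyldimethylsilyloxy)-2-methylhept-1-en-1-yl]zinc bromide | Br[Zn]/C=C(/C)CCCCCO[Si](C)(C)C(C)(C)C
F3 | step 14 | tert-butyl{[(6Z,8E)-9-iodo-6,10-dimethylundeca-6,8-dien-1-yl]oxy}dimethylsilane | CC(C)/C(I)=C\C=C(C)/CCCCCO[Si](C)(C)C(C)(C)C
F4 | step 14 | (6Z,8E)-9-iodo-6,10-dimethylundeca-6,8-dien-1-ol | CC(C)/C(I)=C\C=C(C)/CCCCCO
F5 | step 14 | (6Z,8E)-9-iodo-6,10-dimethylundeca-6,8-dienoic acid | CC(C)/C(I)=C\C=C(C)/CCCCC(=O)O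
F6 | step 14 | mixed pivalic anhydride of F5 | CC(C)/C(I)=C\C=C(C)/CCCCC(=O)OC(=O)C(C)(C)C
F7 | step 14 | (4R)-4-benzyl-3-[(6Z,8E)-9-iodo-6,10-dimethylundeca-6,8-dienoyl]-1,3-oxazolidin-2-one | CC(C)/C(I)=C\C=C(C)/CCCCC(=O)N1[C@H](Cc2ccccc2)COC1=O
F8 | step 14 | Z-dibutylboron enolate of F7 | CC(C)/C(I)=C\C=C(C)/CCC/C=C(\OB(CCCC)CCCC)N1[C@H](Cc2ccccc2)COC1=O
F9 | step 14 | syn-aldol adduct of F7 and 20 (iodo diene analogue of 22) | CC(C)/C(I)=C\C=C(C)/CCC[C@@H](C(=O)N1[C@H](Cc2ccccc2)COC1=O)[C@@H](O)CC[C@@H](C)[C@H](O[Si](CC)(CC)CC)CO[Si](CC)(CC)CC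
F10 | step 14 | iodo diene analogue of diol 23 | CC(C)/C(I)=C\C=C(C)/CCC[C@@H](CO)[C@@H](O)CC[C@@H](C)[C@H](O[Si](CC)(CC)CC)CO[Si](CC)(CC)CC
F11 | step 14 | iodo diene analogue of silyl ether 24 | CC(C)/C(I)=C\C=C(C)/CCC[C@@H](CO[Si](C)(C)C(C)(C)C)[C@@H](O)CC[C@@H](C)[C@H](O[Si](CC)(CC)CC)CO[Si](CC)(CC)CC
F12 | step 14 | iodo diene analogue of sulfonium salt 25 | CC(C)/C(I)=C\C=C(C)/CCC[C@@H](CO[Si](C)(C)C(C)(C)C)[C@@H](O[S+](C)C)CC[C@@H](C)[C@H](O[Si](CC)(CC)CC)CO[S+](C)C.[Cl-].[Cl-]
F13 | step 14 | (2S,3R,7S,11Z,13E)-7-[(tert-butyldimethylsilyloxy)methyl]-14-iodo-3,11,15-trimethyl-6-oxo-2-(triethylsilyloxy)hexadeca-11,13-dienal | CC(C)/C(I)=C\C=C(C)/CCC[C@@H](CO[Si](C)(C)C(C)(C)C)C(=O)CC[C@@H](C)[C@H](O[Si](CC)(CC)CC)C=O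
F14 | step 16 | (1E,3R,4R,8S,12R,13S)-3-bromo-19-(tert-butyldimethylsilyloxy)-4-hydroxy-13-(triethylsilyloxy)cembr-1-ene-9,14-dione | CC(C)/C1=C\[C@@H](Br)[C@@](O)(C)CCC[C@@H](CO[Si](C)(C)C(C)(C)C)C(=O)CC[C@@H](C)[C@H](O[Si](CC)(CC)CC)C1=O
F15 | step 13 | (2S,3S,6R,7S)-1-(tert-butyldimethylsilyloxy)-2-[(4Z)-4,8-dimethylnon-4-en-6-yn-1-yl]-6-methyl-7-(triethylsilyloxy)octane-3,8-diol | CC(C)C#C/C=C(/C)CCC[C@@H](CO[Si](C)(C)C(C)(C)C)[C@@H](O)CC[C@@H](C)[C@H](O[Si](CC)(CC)CC)CO
F16 | step 2 | tert-butyl{[(6Z)-7-iodo-6-methylhept-6-en-1-yl]oxy}dimethylsilane | I/C=C(/C)CCCCCO[Si](C)(C)C(C)(C)C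
A1 | alternative 1 | seco epoxy aldehyde bearing a dimethyl phosphonate on C1 (C2 aldehyde, 3R,4R-epoxide, 8S,12R,13S, silyl ethers as in 28) | O=C[C@@H]1O[C@]1(C)CCC[C@@H](CO[Si](C)(C)C(C)(C)C)C(=O)CC[C@@H](C)[C@H](O[Si](CC)(CC)CC)C(=O)C(C(C)C)P(=O)(OC)OC
A2 | alternative 2 | (1E,10E)-3,4-epoxycembra-1,10-diene-9,14-dione with silyl ethers as in 29 (3S,4R,8S,12R,13S) | CC(C)/C1=C\[C@@H]2O[C@]2(C)CCC[C@@H](CO[Si](C)(C)C(C)(C)C)C(=O)/C=C/[C@@H](C)[C@H](O[Si](CC)(CC)CC)C1=O
A3 | alternative 3 | 15,16,17-trinor-3,4-epoxy-14-hydroxycembr-1-yn-9-one with silyl ethers as in 29 (3S,4R,8S,12R,13S, C14 unassigned) | OC1C#C[C@@H]2O[C@]2(C)CCC[C@@H](CO[Si](C)(C)C(C)(C)C)C(=O)CC[C@@H](C)[C@@H]1O[Si](CC)(CC)CC
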